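Double product takes two reagent for each starting material, as I read its name, so in summer, with 10.0 mM of reagent against 20 mM of starting material, reagent is the limiting reagent.

| setting | north | east | autumn | midnight | summer |
|---|---|---|---|---|---|
| starting material | 20 mM (fed, over 2.5 min) | 20 mM (fed, over 2.5 min) | 20 mM (fed, over 2.5 min) | 20 mM (fed, over 2.5 min) | 20 mM (fed, over 2.5 min) |
| reagent | 12 mM | 75 mM | 60.0 mM | 40.0 mM | 10.0 mM |
| remark | run made earlier; the fed solution adds 0.10 times the starting volume | run made earlier; the fed solution adds 0.10 times the starting volume | the fed solution adds 0.10 times the starting volume | the fed solution adds 0.10 times the starting volume | the fed solution adds 0.10 times the starting volume |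
| time |  |  | 20 min | 20 min | 20 min |

- north (time / min: double product / %, single product / %): 1.00: 17.1, 8.6; 2.50: 23.5, 8.3; 6.00: 23.6, 2.4; 15.0: 23.4, 0.2
- east (time / min: double product / %, single product / %): 2.00: 76.0, 1.0; 5.00: 100.1, 0; 10.0: 99.8, 0.6; 15.0: 99.8, 0.1

(each reading ± 0.5 percentage points)

- amounts are per litre of the starting volume; all of the dose is in the solution fed
- percentages count the whole charge, also what has not yet gone in

* which of these holds the largest part of the starting material at the end of autumn (starting material / single product / double product)
* which of these holds the largest part of the starting material at the end of midnight (starting material / single product / double product)
* which of these holds the largest part of the starting material at the end of summer (starting material / single product / double product)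
* final double product in summer, as a percentage of the starting material charged

I read the north run as a ladder. On the first rung, double product already stood at 17.1% after 1.00 min, when 40.0% of the feed had gone in. On the next rung, double product stopped rising: it read 23.5% at the end of the feed and 23.4% at 15.0 min. The last rung in north was the fade of single product after the feed, from 8.3% to 2.4% in 3.50 min, a reading of 1.96 min for its half-life. From the end of the feed to 20 min, summer has 8.95 such half-lives, so I expected its end to show a finished balance.

The mean of north's flat readings, each scattered by 0.5 percentage points, is 23.5%, or 4.70 mM of double product. Twice that, taken from the 12 mM charged, leaves 2.60 mM, and this lost reagent, the reagent charged that never reached double product, is what I carried over. Taken from summer's charge, it gave me 18.5% of double product, and I expected starting material to lead there. Autumn's reagent exceeds what full conversion and the loss need, and the loss is small against midnight's charge, so I expected double product to lead in both.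

The forecast named double product for autumn, double product for midnight and starting material for summer, with 18.5% of double product in summer, reasoning “so single product is reverting to starting material, and the reagent it consumed is wasted”.

The flasks ended with double product leading autumn at 99.8%, double product leading midnight at 98.7%, and starting material leading summer at 55.8%, with 18.6% of double product.

    starting material + reagent → single product (k = 8.35 M⁻¹ s⁻¹)
    reagent + single product → double product (k = 10.2 M⁻¹ s⁻¹)
    starting material + single product → side product (k = 0.668 M⁻¹ s⁻¹)

At 0.666 min in summer, reagent used single product 35 times as fast as starting material did. Half of the turnover to double product was done by 0.669 min, and of that to side product by 3.06 min. Summer's lost reagent came to 2.56 mM. The flask like summer but with 4.0 mM of reagent reckons to 3.50% of double product with north's loss, but it held 4.94%, having lost 2.02 mM.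

The earlier runs and the new flask were computed with made-up constants; scatter was added.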